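**Retrosynthetic overview**

1. The target is cut at the C3–O ester bond into all-E (3R)-β-cryptoxanthin and oleic acid. The ester is made last, so the (Z)-alkene of the acyl chain never meets the conditions that equilibrate the polyene.
2. (3R)-β-Cryptoxanthin is cut at C7=C8 (Wittig) into a ring A C10 phosphonium salt (C1–C7 with C16, C17, C18) and the commercial C30 β-apo-8'-carotenal, which already holds ring B and the whole chain.
3. The C10 salt comes from (3R)-3-hydroxy-β-cyclogeraniol 7-silyl ether, made by reagent-controlled asymmetric hydroboration–oxidation of the C3=C4 bond of safranol silyl ether, itself from safranal.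
4. Feature on which the plan rests: the only stereocentre, the C3 carbinol carbon of ring A, is one end of the C3=C4 alkene of the achiral 3,4-didehydro ring of safranal, while C5=C6 of that ring is tetrasubstituted and closed to a bulky borane.
5. Ring order: no ring is built; ring A is bought with safranal and ring B with the apocarotenal.

Key step: step 3

Remark on the chemistry: carotenoid numbering is used (ring A: C1 = CMe2, C3 = carbinol carbon, C5=C6 = ring alkene, C7 = exocyclic carbon). "(+)-Ipc2BH" means the borane made from (−)-α-pinene. Its sense of induction is assigned from the topicity rule for cis-alkenes and should be confirmed by correlation at diol 6.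

**Step 1**
Reactants: 1 safranal
Product: 2 safranol [(2,6,6-trimethylcyclohexa-1,3-dien-1-yl)methanol]
Conditions: NaBH4, CeCl3·7H2O, MeOH, 0 °C
Reagents that add atoms: none
Why: Luche-type 1,2-reduction of the conjugated aldehyde by borohydride should give the primary allylic alcohol and leave the ring diene untouched.

**Step 2**
Reactants: 2 safranol
Product: 3 safranol tert-butyldimethylsilyl ether
Conditions: TBSCl, imidazole, DMF, 0 °C → rt
Reagents that add atoms: tert-butyldimethylsilyl chloride, CC(C)(C)[Si](C)(C)Cl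
Why: Imidazole-promoted silylation of a primary alcohol removes the O–H that would consume borane and puts a bulky group at C7 that further shields C5=C6.

**Step 3**
Reactants: 3 safranol tert-butyldimethylsilyl ether
Product: 5 (3R)-3-hydroxy-β-cyclogeraniol 7-TBS ether [(1R)-4-(tert-butyldimethylsilyloxymethyl)-3,5,5-trimethylcyclohex-3-en-1-ol], via trialkylborane 4 (not isolated)
Conditions: (−)-α-pinene (2.3 equiv per boron), BH3·SMe2, THF, 0 °C, aged cold [gives (+)-Ipc2BH, about 1.3 equiv]; then 3, THF, −25 → 0 °C; then 3 M NaOH, 30% H2O2, 0 °C → rt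
Reagents that add atoms: hydrogen peroxide, OO (oxygen of the C3 hydroxyl); the boron and the two isopinocampheyl groups of 4 come from (+)-Ipc2BH, B([C@H]1C[C@H]2C[C@@H]([C@@H]1C)C2(C)C)[C@H]1C[C@H]2C[C@@H]([C@@H]1C)C2(C)C, and are lost again on oxidation
Why: Asymmetric hydroboration–oxidation: the B–H bond of (+)-Ipc2BH adds syn across the cis-disubstituted C3=C4 bond through a four-centre transition state, and alkaline H2O2 then replaces boron by oxygen through migration of C3 from boron to oxygen with retention. The closest known reaction type is the diisopinocampheylborane hydroboration of cis-alkenes and cyclic 1,3-dienes, which has been run on O-protected safranol. No ring is closed and no skeletal bond is formed; only the C3–O and C4–H bonds are made. The one new stereocentre, C3, is set by the reagent alone because 3 is achiral: the borane from (−)-α-pinene, which turns cis-but-2-ene into (S)-butan-2-ol, should by the same topicity deliver boron to the ring face that gives 3R. The step needs boron at C3 and not at C4, and reaction at C3=C4 and not at C5=C6. C4 lies next to the fully substituted C5 with its C18 methyl, which a borane as bulky as Ipc2BH should avoid, and the tetrasubstituted C5=C6 bond, flanked by the C1 gem-dimethyl group and the CH2OTBS arm, should not react.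

**Step 4**
Reactants: 5 (3R)-3-hydroxy-β-cyclogeraniol 7-TBS ether
Product: 6 (3R)-3-hydroxy-β-cyclogeraniol [(1R)-4-(hydroxymethyl)-3,5,5-trimethylcyclohex-3-en-1-ol]
Conditions: Bu4NF, THF, 0 °C → rt
Reagents that add atoms: none
Why: Fluoride-induced desilylation frees the primary allylic alcohol without touching C3, and the diol is the point at which enantiomeric purity can be checked and, if it crystallises suitably, raised.

**Step 5**
Reactants: 6 (3R)-3-hydroxy-β-cyclogeraniol
Product: 7 [(4R)-4-hydroxy-2,6,6-trimethylcyclohex-1-en-1-yl]methyl(triphenyl)phosphonium bromide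
Conditions: PPh3·HBr, MeOH, rt; precipitate with Et2O
Reagents that add atoms: triphenylphosphine hydrobromide, [Br-].c1ccc(cc1)[PH+](c1ccccc1)c1ccccc1
Why: Acid-promoted ionisation of the primary allylic alcohol to the C7/C5 allyl cation and capture by PPh3 at the primary end (SN1-type Wittig salt formation, as used for cyclogeranyl and polyenyl salts) should be selective, because the non-allylic secondary C3–OH does not ionise under these conditions.

**Step 6**
Reactants: 7 the C10 phosphonium bromide; 8 β-apo-8'-carotenal
Product: 10 (3R)-β-cryptoxanthin as 7E/7Z mixture, via ylide sodium alkoxide 9 (not isolated)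
Conditions: 7 (1.3 equiv), NaN(SiMe3)2 (2 equiv per 7), THF, −78 → 0 °C; then 8, THF, 0 °C → rt, Ar, dark; aq. NH4Cl
Reagents that add atoms: none
Why: Wittig olefination, in which the semi-stabilised allylic ylide adds to the aldehyde carbon (which becomes C8) and the oxaphosphetane collapses to the C7=C8 alkene and Ph3P=O, should join the C10 and C30 halves; the C3 alkoxide is a spectator that is reprotonated on work-up, and the E/Z outcome at C7=C8 does not matter because step 7 equilibrates it.

**Step 7**
Reactants: 10 (3R)-β-cryptoxanthin as 7E/7Z mixture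
Product: 11 all-E (3R)-β-cryptoxanthin
Conditions: n-heptane, reflux, Ar, dark; cool and crystallise
Reagents that add atoms: none
Why: Thermal E/Z isomerisation of the polyene should drain the 7Z isomer, which is strained by the clash between the ring methyls and the C9 end of the chain, into the all-E isomer that crystallises best; a trace of I2 under visible light is the usual accelerant if the thermal equilibration is slow, and it is harmless here because no oleate is present yet.

**Step 8**
Reactants: 11 all-E (3R)-β-cryptoxanthin; 12 oleic acid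
Product: 14 (3R)-β-cryptoxanthin oleate (CNP0152321.1), via O-acylisourea 13 (not isolated)
Conditions: 12 (1.5 equiv), DCC, DMAP (cat.), CH2Cl2, 0 °C → rt, Ar, dark
Reagents that add atoms: none
Why: Steglich esterification, in which DCC activates the acid as the O-acylisourea and DMAP relays the acyl group to the unhindered secondary C3–OH, never breaks the C3–O bond, so the R configuration is kept, and the neutral cold conditions should leave both the all-E polyene and the (Z)-alkene of the acyl chain unchanged.

**Compound list**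

1 | safranal | CC1=C(C=O)C(C)(C)CC=C1 | starting material
2 | safranol | CC1=C(CO)C(C)(C)CC=C1 | intermediate
3 | safranol tert-butyldimethylsilyl ether | CC1=C(CO[Si](C)(C)C(C)(C)C)C(C)(C)CC=C1 | intermediate
4 | (3R)-3-(diisopinocampheylboryl)-β-cyclogeraniol 7-TBS ether (Ipc groups from (−)-α-pinene) | B([C@H]1C[C@H]2C[C@@H]([C@@H]1C)C2(C)C)([C@H]1C[C@H]2C[C@@H]([C@@H]1C)C2(C)C)[C@@H]1CC(C)=C(CO[Si](C)(C)C(C)(C)C)C(C)(C)C1 | intermediate (not isolated)
5 | (3R)-3-hydroxy-β-cyclogeraniol 7-TBS ether | O[C@@H]1CC(C)=C(CO[Si](C)(C)C(C)(C)C)C(C)(C)C1 | intermediate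
6 | (3R)-3-hydroxy-β-cyclogeraniol | O[C@@H]1CC(C)=C(CO)C(C)(C)C1 | intermediate
7 | [(4R)-4-hydroxy-2,6,6-trimethylcyclohex-1-en-1-yl]methyl(triphenyl)phosphonium bromide | O[C@@H]1CC(C)=C(C[P+](c2ccccc2)(c2ccccc2)c2ccccc2)C(C)(C)C1.[Br-] | intermediate
8 | β-apo-8'-carotenal | CC1=C(/C=C/C(C)=C/C=C/C(C)=C/C=C/C=C(C)/C=C/C=C(C)/C=O)C(C)(C)CCC1 | starting material
9 | ylide of 7 as its sodium 3-alkoxide | [Na+].[O-][C@@H]1CC(C)=C(C=P(c2ccccc2)(c2ccccc2)c2ccccc2)C(C)(C)C1 | intermediate (not isolated)
10 | (3R)-β-cryptoxanthin, 7E/7Z mixture (C7=C8 undefined, all other chain alkenes E) | O[C@@H]1CC(C)=C(C=C/C(C)=C/C=C/C(C)=C/C=C/C=C(C)/C=C/C=C(C)/C=C/C2=C(C)CCCC2(C)C)C(C)(C)C1 | intermediate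
11 | all-E (3R)-β-cryptoxanthin | O[C@@H]1CC(C)=C(/C=C/C(C)=C/C=C/C(C)=C/C=C/C=C(C)/C=C/C=C(C)/C=C/C2=C(C)CCCC2(C)C)C(C)(C)C1 | intermediate
12 | oleic acid | CCCCCCCC/C=C\CCCCCCCC(=O)O | starting material
13 | O-oleoyl-N,N'-dicyclohexylisourea | CCCCCCCC/C=C\CCCCCCCC(=O)OC(=NC1CCCCC1)NC1CCCCC1 | intermediate (not isolated)
14 | (3R)-β-cryptoxanthin oleate, all-E polyene, (9Z) acyl chain | CCCCCCCC/C=C\CCCCCCCC(=O)O[C@@H]1CC(C)=C(/C=C/C(C)=C/C=C/C(C)=C/C=C/C=C(C)/C=C/C=C(C)/C=C/C2=C(C)CCCC2(C)C)C(C)(C)C1 | target

**Step count**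

Total steps: 8. Longest linear sequence: 8 steps (1 → 14); 8 and 12 enter as purchased compounds.

**Steps most likely to fail, with fallbacks**

1. Step 6 (Wittig). The ylide carbon sits between the C1 gem-dimethyl group and the C5 methyl, and the aldehyde is α-methyl-branched. Addition may therefore be slow enough that ylide decay and base-induced damage to the polyenal win. Fallback: reverse the polarity of the same C7=C8 Wittig. It sets out from 6 and 8 and returns at 10. The allylic alcohol of 6 is oxidised selectively (MnO2, CH2Cl2, rt) to (3R)-3-hydroxy-β-cyclocitral F1. Aldehyde 8 is reduced (NaBH4, EtOH/THF, 0 °C) to β-apo-8'-carotenol F2, which with PPh3·HBr (MeOH/CH2Cl2, rt) should give β-apo-8'-carotenyl(triphenyl)phosphonium bromide F3. NaOMe (MeOH/CH2Cl2, 0 °C → rt) converts F3 into the polyenyl ylide F4, whose unhindered chain-end carbon adds to F1 to give 10, which then goes through step 7.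

2. Step 3 (hydroboration). Facial selectivity may be insufficient, giving material of low enantiomeric purity at C3. Boron may also go in part to C4, the position the parent cyclohexa-1,3-diene prefers; that would give an allylic alcohol, separable by chromatography. Fallback: achiral hydroboration followed by enzymatic kinetic resolution. It sets out from 3 and returns at 5. Disiamylborane (from BH3·THF and 2-methylbut-2-ene, THF, 0 °C) should give the racemic C3 disiamylborane adduct F5, oxidised (NaOH, H2O2) to racemic 3-hydroxy-β-cyclogeraniol 7-TBS ether F6. Lipase-catalysed transesterification (Burkholderia cepacia lipase, vinyl acetate, MTBE, rt) should, by the usual empirical rule for secondary alcohols, acylate the 3R enantiomer to the (3R)-acetate F7 and leave the (3S)-alcohol F8. After chromatographic separation F7 is methanolysed (K2CO3, MeOH, rt) to 5. Should the enzyme prefer the 3S alcohol, the unreacted alcohol fraction is 5 itself.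

3. Step 8 (esterification). Acylation may stall, with acyl transfer to the N-acylurea and slow oxidative or acid-induced decay and E/Z scrambling of the polyene during a long reaction and chromatography. Fallback: install the oleate before the polyene exists. It sets out from 5 and returns at 14. Alcohol 5 is acylated with 12 (DCC, DMAP, CH2Cl2) to the (3R)-oleate 7-TBS ether F9. HF·pyridine (THF, 0 °C) frees the (3R)-3-oleoyloxy-β-cyclogeraniol F10. PPh3·HBr in CH2Cl2 (no methanol, to avoid transesterification) gives the oleoyloxy phosphonium bromide F11. Wittig reaction with 8 in refluxing 1,2-epoxybutane, where the epoxide takes up HBr and no alkoxide base touches the ester, proceeds through the ylide F12 to the 7E/7Z mixture of the ester F13. Purely thermal isomerisation (n-heptane, reflux, dark, no iodine, so the (Z)-alkene of the acyl chain is not touched) then gives 14.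

**Further compounds**

F1 | step 6 | (3R)-3-hydroxy-β-cyclocitral | O[C@@H]1CC(C)=C(C=O)C(C)(C)C1
F2 | step 6 | β-apo-8'-carotenol | CC1=C(/C=C/C(C)=C/C=C/C(C)=C/C=C/C=C(C)/C=C/C=C(C)/CO)C(C)(C)CCC1
F3 | step 6 | β-apo-8'-carotenyl(triphenyl)phosphonium bromide | CC1=C(/C=C/C(C)=C/C=C/C(C)=C/C=C/C=C(C)/C=C/C=C(C)/C[P+](c2ccccc2)(c2ccccc2)c2ccccc2)C(C)(C)CCC1.[Br-]
F4 | step 6 | ylide of F3 | CC1=C(/C=C/C(C)=C/C=C/C(C)=C/C=C/C=C(C)/C=C/C=C(C)/C=P(c2ccccc2)(c2ccccc2)c2ccccc2)C(C)(C)CCC1
F5 | step 3 | racemic 3-(disiamylboryl)-β-cyclogeraniol 7-TBS ether | CC(C)C(C)B(C(C)C(C)C)C1CC(C)=C(CO[Si](C)(C)C(C)(C)C)C(C)(C)C1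
F6 | step 3 | racemic 3-hydroxy-β-cyclogeraniol 7-TBS ether | OC1CC(C)=C(CO[Si](C)(C)C(C)(C)C)C(C)(C)C1
F7 | step 3 | (3R)-3-acetoxy-β-cyclogeraniol 7-TBS ether | CC(=O)O[C@@H]1CC(C)=C(CO[Si](C)(C)C(C)(C)C)C(C)(C)C1
F8 | step 3 | (3S)-3-hydroxy-β-cyclogeraniol 7-TBS ether | O[C@H]1CC(C)=C(CO[Si](C)(C)C(C)(C)C)C(C)(C)C1
F9 | step 8 | (3R)-3-oleoyloxy-β-cyclogeraniol 7-TBS ether | CCCCCCCC/C=C\CCCCCCCC(=O)O[C@@H]1CC(C)=C(CO[Si](C)(C)C(C)(C)C)C(C)(C)C1
F10 | step 8 | (3R)-3-oleoyloxy-β-cyclogeraniol | CCCCCCCC/C=C\CCCCCCCC(=O)O[C@@H]1CC(C)=C(CO)C(C)(C)C1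
F11 | step 8 | [(4R)-4-oleoyloxy-2,6,6-trimethylcyclohex-1-en-1-yl]methyl(triphenyl)phosphonium bromide | CCCCCCCC/C=C\CCCCCCCC(=O)O[C@@H]1CC(C)=C(C[P+](c2ccccc2)(c2ccccc2)c2ccccc2)C(C)(C)C1.[Br-]
F12 | step 8 | ylide of F11 | CCCCCCCC/C=C\CCCCCCCC(=O)O[C@@H]1CC(C)=C(C=P(c2ccccc2)(c2ccccc2)c2ccccc2)C(C)(C)C1
F13 | step 8 | (3R)-β-cryptoxanthin oleate, 7E/7Z mixture | CCCCCCCC/C=C\CCCCCCCC(=O)O[C@@H]1CC(C)=C(C=C/C(C)=C/C=C/C(C)=C/C=C/C=C(C)/C=C/C=C(C)/C=C/C2=C(C)CCCC2(C)C)C(C)(C)C1
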